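The pitfall was to rank these set-ups by how fast they make target, when the share asked for falls with the hours finished target spends beside reagent, which turns it into over-reaction product.

| flask | substrate | reagent | free catalyst | remark | time |
|---|---|---|---|---|---|
| ochre | 0.060 M | 0.078 M | 0.19 mM | run made earlier |  |
| grey | 0.060 M | 0.078 M | 0.38 mM | run made earlier |  |
| Monday's | 0.060 M (fed, over 9.60 h) | 0.0780 M | 0.19 mM | a stirred flask in which substrate is dosed at a steady rate over 9.60 h without added volume, worked up at 12 h | 12 h |
| Tuesday's | 0.060 M | 0.0780 M | 0.19 mM | everything together in a closed stirred flask, run for 12 h | 12 h |
| Thursday's | 0.060 M | 0.0780 M (fed, over 9.60 h) | 0.19 mM | a stirred flask in which reagent is dosed at a steady rate over 9.60 h without added volume, worked up at 12 h | 12 h |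
| Wednesday's | 0.060 M | 0.0780 M | 0.19 mM | one stirred flow tank at steady state, fed with the mixture as stated, mean residence time 12 h |  |

- ochre (time / h: target / %, over-reaction product / %): 1.00: 3, 0; 3.00: 6, 2; 6.00: 8, 9; 8.00: 5, 10; 12.0: 2, 17
- grey (time / h: target / %, over-reaction product / %): 0.200: 1, 0; 0.667: 4, 0; 1.00: 8, 1; 1.50: 9, 3; 2.50: 10, 7

(readings scatter by 1.5 percentage points)

* the set-up with the highest share of target in all that became target or over-reaction product, at the outlet or at the end ("none" if the first two lie within 2 percentage points) (Monday's / Tuesday's / Thursday's / Wednesday's / none)
* share of target in all that became target or over-reaction product, at the outlet or at the end, Monday's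
* share of target in all that became target or over-reaction product, at the outlet or at the end, Tuesday's
* share of target in all that became target or over-reaction product, at the outlet or at the end, Thursday's
* share of target in all that became target or over-reaction product, at the outlet or at the end, Wednesday's

- the stated concentrations are those of everything mixed, before any reaction; amounts are the same in each set-up
- the feed brings no volume worth counting
- the earlier runs were made in a closed, stirred flask

1. In the ochre run, which has Tuesday's recipe, over-reaction product reached 17% at 12.0 h. I divided that by the trapezoid area under the target curve and read 0.291 h⁻¹. This is the over-reaction constant, the fraction of standing target lost per hour, pseudo-first-order with reagent taken near its charge.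

2. Extreme one: a closed flask makes its target in one burst at the start. The share is then e^(−constant × time), or 3.06% at 12 h.

3. Extreme two: a closed flask makes target steadily throughout. Integrating gives (1 − e^(−x))/x, with x the constant times the time, or 27.8%.

4. The ochre readings stood at 89.5% of their last total by 6.00 h, so I read the making in the ochre run as fading early. Its last reading gives a share of 10.5%, which is above the burst and below the steady case. I took that for Tuesday's, and I put Monday's and Thursday's, whose catalyst is also charged at the start, near it.

5. In Wednesday's tank, fresh catalyst keeps arriving. The steady balance cancels the making rate and leaves 1/(1 + constant × residence time), or 22.3%. I therefore chose Wednesday's.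

6. The forecast gave Monday's 26%, Tuesday's 13%, Thursday's 29% and Wednesday's 22%, and named Thursday's: “Thursday's leads narrowly, and the reagent order is an assumption.” I differed from it on the dosed flasks and on the winner.

Wednesday's gave 22.1%, the highest, against 22.3% reckoned; Monday's gave 15.2%, Tuesday's 12.6% and Thursday's 13.6%.

    catalyst intermediate C → free catalyst + target (k = 84.6 h⁻¹)
    reagent + free catalyst → catalyst intermediate A (k = 1200 L mol⁻¹ h⁻¹)
    reagent + free catalyst → spent catalyst B (k = 3.13 L mol⁻¹ h⁻¹)
    substrate + catalyst intermediate B → catalyst intermediate C (k = 5210 L mol⁻¹ h⁻¹)
    free catalyst → spent catalyst A (k = 1.27 h⁻¹)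
    catalyst intermediate A → catalyst intermediate B (k = 22.3 h⁻¹)
    reagent + target → over-reaction product (k = 4.56 L mol⁻¹ h⁻¹)

Target's half-life against over-reaction on Tuesday's charge was 1.9 h, short against the 12 h. The same band of 3.06% to 27.8% also holds the grey flask, with its doubled catalyst, taken to that time: its share came to 16.4%.

Readings and results stem from a simulated flask with made-up constants; the scatter is artificial.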